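**Retrosynthetic overview**
1. The central 4α→8 bond is cut to two copies of one bromine-capped dimer 14; each 4β→6 bond is cut to the C4 cation of ether 12 and the 8-bromo ether 11.
2. Both enantiomeric monomers 10 (2S,3S) and 12 (2R,3R) come from one racemic flavan-3-one 9 by catalyst-controlled dynamic kinetic resolution, which sets C2 and C3 together (eight of eleven stereocentres). The three C4 centres are relayed from C3 by attack anti to the 3-OH.
3. Ring C of every unit is not closed as a pyran. The rhodium carbene from diazoketone 6 adds to ring A (dearomatising Buchner step) and gives a furan-3-one (O1, C2, C3, C4, C8a) fused to a norcaradiene/cycloheptatriene. Acid then expands this five-membered ring to the six-membered ring (O1, C2, C3, C4, C4a, C8a) while ring A rearomatises.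
4. Enabling feature: ring A is a phloroglucinol ring whose O1-bearing carbon C8a lies between two equivalent CH carbons, and C3 bears oxygen. At the ketone level C3 makes C4 an acceptor carbon opposite the donor O1 on C8a, so the cyclopropane bond C4–C8a breaks selectively; the same ketone makes C2–H labile for the resolution.
5. Ring order: rings A and B bought; cyclopropane plus furanone (7), then pyranone ring C (9); then the 4β→6 bond (dimer 14, used twice), the 4α→8 bond, and global hydrogenolysis.

Key step: step 4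

Remark: from the SMILES, units 1 and 3 are (2R,3R) epicatechin units, units 2 and 4 are (2S,3S) ent-epicatechin units, and every C4 substituent is trans to the neighbouring 3-OH.
Assumption: RuCl(p-cymene)[(S,S)-TsDPEN] is taken to give the (2S,3S)-alcohol 10 and its (R,R)-antipode the (2R,3R)-alcohol 12. Both antipodes are needed, so a reversed sense of induction only exchanges the catalysts of steps 5 and 7.

Step 1
Reactants: 1 3,4-bis(benzyloxy)benzaldehyde
Product: 2 rac-1-[3,4-bis(benzyloxy)phenyl]-2,2,2-trichloroethan-1-ol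
Conditions: CHCl3 (reagent and solvent), DBU (1.1 equiv), 0 °C → rt
Reagents that add atoms: chloroform ClC(Cl)Cl
Why: base-mediated addition of the trichloromethyl anion to the aldehyde (trichloromethyl carbinol synthesis), racemic by design because this carbon, the future C2, is set in steps 5 and 7.

Step 2
Reactants: 2 rac-1-[3,4-bis(benzyloxy)phenyl]-2,2,2-trichloroethan-1-ol; 3 3,5-bis(benzyloxy)phenol
Product: 4 rac-2-[3,5-bis(benzyloxy)phenoxy]-2-[3,4-bis(benzyloxy)phenyl]acetic acid
Conditions: NaOH (5 equiv), DME–H2O, 0 °C → rt; then 1 M HCl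
Reagents that add atoms: sodium hydroxide [Na+].[OH-]
Why: Jocic–Reeve reaction, in which hydroxide closes the gem-dichloroepoxide, the phenoxide of 3 opens it through oxygen at the benzylic carbon and the resulting acyl chloride is hydrolysed to the acid, the stereocentre again being left racemic.

Step 3
Reactants: 4 rac-2-[3,5-bis(benzyloxy)phenoxy]-2-[3,4-bis(benzyloxy)phenyl]acetic acid
Product: 6 rac-1-diazo-3-[3,5-bis(benzyloxy)phenoxy]-3-[3,4-bis(benzyloxy)phenyl]propan-2-one, via mixed anhydride 5 (not isolated)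
Conditions: i-BuOCOCl, N-methylmorpholine, THF, −15 °C; then CH2N2, Et2O, 0 °C
Reagents that add atoms: diazomethane C=[N+]=[N-]; isobutyl chloroformate CC(C)COC(Cl)=O (its atoms stay in 5 only)
Why: acylation of diazomethane by a mixed carbonic anhydride (first stage of the Arndt–Eistert sequence), a mild activation that should leave the benzyl ethers and the α-aryloxy group untouched.

Step 4
Reactants: 6 rac-1-diazo-3-[3,5-bis(benzyloxy)phenoxy]-3-[3,4-bis(benzyloxy)phenyl]propan-2-one
Product: 9 rac-5,7-bis(benzyloxy)-2-[3,4-bis(benzyloxy)phenyl]chroman-3-one, via norcaradiene 7 (not isolated), via cycloheptafuranone 8 (not isolated)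
Conditions: Rh2(OAc)4 (1 mol %), CH2Cl2, slow addition of 6, 40 °C; then CF3CO2H (1 equiv), 0 °C → rt, one pot
Reagents that add atoms: none
Why: Dirhodium tetraacetate should convert 6 into a rhodium carbene at C4 that adds across the C8a–C4a bond of the electron-rich ring A (intramolecular Buchner reaction), closing the cyclopropane by [2+1] addition and in the same event the five-membered furan-3-one ring (O1, C2, C3, C4, C8a) by bonding C4 to the ipso carbon C8a, to give norcaradiene 7 in equilibrium with cycloheptatriene 8 through disrotatory six-electron electrocyclic opening. Norcaradiene 7 is a donor–acceptor cyclopropane (O1 on C8a as donor, the C3 ketone on C4 as acceptor), so trifluoroacetic acid should cleave the C4–C8a bond with push from O1 and loss of the C4a proton, which rearomatises ring A and leaves C4 on C4a: a 1,2-shift that expands the furanone to the six-membered pyranone ring C (O1, C2, C3, C4, C4a, C8a). The closest known reaction type is the rhodium-carbene cyclisation of aryloxymethyl diazoketones to cyclohepta[b]furan-3-ones and their acid-induced rearrangement to chroman-3-ones. No lasting stereocentre is created: C2 is already present and is left racemic on purpose, because it is epimerisable next to the C3 ketone and is set together with C3 in steps 5 and 7, while the stereocentres of 7 and 8 at C4, C4a and C8a vanish on aromatisation. The step needs chemoselectivity for ring A over the ortho positions of ring B (which would close a 2-indanone) and over the remote benzylic C–H bonds, and a single regiochemistry on ring A; the first should be secured by the much higher nucleophilicity of the 1,3,5-trioxygenated ring, the second by the symmetry of the 3,5-bis(benzyloxy)phenyl ether, whose two ortho positions are equivalent.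

Step 5
Reactants: 9 rac-5,7-bis(benzyloxy)-2-[3,4-bis(benzyloxy)phenyl]chroman-3-one
Product: 10 (2S,3S)-5,7,3',4'-tetra-O-benzylepicatechin (tetra-O-benzyl-ent-epicatechin)
Conditions: RuCl(p-cymene)[(S,S)-TsDPEN] (2 mol %), HCO2H–Et3N (5:2), DMF, 40 °C, argon
Reagents that add atoms: none
Why: Noyori-type asymmetric transfer hydrogenation under dynamic kinetic resolution, in which C2–H (benzylic, α to the ketone and to the aryloxy oxygen) should epimerise through the enol faster than reduction, the catalyst reduces the (2S)-ketone preferentially and hydride arrives anti to the pseudo-equatorial 2-aryl group, so that C2 and C3 are set together as the 2,3-cis (2S,3S) alcohol.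

Step 6
Reactants: 10 (2S,3S)-5,7,3',4'-tetra-O-benzylepicatechin
Product: 11 (2S,3S)-8-bromo-5,7,3',4'-tetra-O-benzylepicatechin
Conditions: NBS (1.0 equiv), CH2Cl2, −78 °C → rt
Reagents that add atoms: N-bromosuccinimide O=C1CCC(=O)N1Br
Why: electrophilic aromatic bromination that should be selective for C8 of ring A because C6 lies between two benzyloxy groups, the bromine serving later to block C8 so that coupling goes to C6.

Step 7
Reactants: 9 rac-5,7-bis(benzyloxy)-2-[3,4-bis(benzyloxy)phenyl]chroman-3-one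
Product: 12 (2R,3R)-5,7,3',4'-tetra-O-benzylepicatechin
Conditions: RuCl(p-cymene)[(R,R)-TsDPEN] (2 mol %), HCO2H–Et3N (5:2), DMF, 40 °C, argon
Reagents that add atoms: none
Why: the mirror-image Noyori-type dynamic kinetic resolution of step 5, the enantiomeric catalyst selecting the (2R)-ketone from the equilibrating racemate and delivering hydride anti to the 2-aryl group to give the 2,3-cis (2R,3R) alcohol.

Step 8
Reactants: 12 (2R,3R)-5,7,3',4'-tetra-O-benzylepicatechin
Product: 13 4β-(2-ethoxyethoxy)-5,7,3',4'-tetra-O-benzylepicatechin (3,4-trans)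
Conditions: DDQ (2 equiv), 2-ethoxyethanol (5 equiv), CH2Cl2, rt
Reagents that add atoms: 2-ethoxyethanol CCOCCO
Why: DDQ-mediated benzylic oxidation, in which hydride abstraction from C4 gives the ring-A-stabilised cation that the alcohol should trap anti to the pseudo-axial 3-OH, setting C4 as the 4β (3,4-trans) ether.

Step 9
Reactants: 13 4β-(2-ethoxyethoxy)-5,7,3',4'-tetra-O-benzylepicatechin; 11 (2S,3S)-8-bromo-5,7,3',4'-tetra-O-benzylepicatechin (3 equiv)
Product: 14 [5,7,3',4'-tetra-O-benzylepicatechin]-(4β→6)-[8-bromo-5,7,3',4'-tetra-O-benzyl-ent-epicatechin]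
Conditions: TMSOTf (0.1 equiv), CH2Cl2, −78 → −40 °C; Et3N quench
Reagents that add atoms: none
Why: Lewis-acid ionisation of the C4 ether and Friedel–Crafts attack by C6 of 11 (its C8 being bromine-capped), which should occur anti to the 3-OH of the cation to give the 4β (3,4-trans) interflavan bond, the excess of 11 suppressing self-condensation of 13.

Step 10
Reactants: 14 [5,7,3',4'-tetra-O-benzylepicatechin]-(4β→6)-[8-bromo-5,7,3',4'-tetra-O-benzyl-ent-epicatechin]
Product: 15 [8-bromo-5,7,3',4'-tetra-O-benzylepicatechin]-(4β→6)-[8-bromo-5,7,3',4'-tetra-O-benzyl-ent-epicatechin]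
Conditions: NBS (1.05 equiv), CH2Cl2, −78 → −20 °C
Reagents that add atoms: N-bromosuccinimide O=C1CCC(=O)N1Br
Why: electrophilic aromatic bromination at C8 of the upper unit, the most reactive free ring-A position of 14, which caps the future electrophile against self-condensation.

Step 11
Reactants: 15 [8-bromo-5,7,3',4'-tetra-O-benzylepicatechin]-(4β→6)-[8-bromo-5,7,3',4'-tetra-O-benzyl-ent-epicatechin]
Product: 16 dimer 15 carrying a 4α-(2-ethoxyethoxy) group (trans to 3-OH) on the lower ent-epicatechin unit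
Conditions: DDQ (2.5 equiv), 2-ethoxyethanol (5 equiv), CH2Cl2, rt
Reagents that add atoms: 2-ethoxyethanol CCOCCO
Why: DDQ benzylic oxidation that should select the C4H2 group of the lower unit, whose pseudo-axial C–H is aligned with ring A, over the shielded pseudo-equatorial C4–H of the upper unit, the cation being trapped anti to the 3-OH to set the 4α (3,4-trans) ether.

Step 12
Reactants: 16 4α-(2-ethoxyethoxy) dimer; 14 [5,7,3',4'-tetra-O-benzylepicatechin]-(4β→6)-[8-bromo-5,7,3',4'-tetra-O-benzyl-ent-epicatechin] (1.5 equiv)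
Product: 17 hexadeca-O-benzyl-8,8',8'''-tribromo tetramer
Conditions: TMSOTf (0.1 equiv), CH2Cl2, −78 → −40 °C; Et3N quench
Reagents that add atoms: none
Why: Lewis-acid-promoted Friedel–Crafts interflavan coupling in which C8 of the upper unit of 14 (its only unhindered nucleophilic position, the lower unit being bromine-capped) should attack the C4 cation of the ent-epicatechin unit of 16 anti to its 3-OH, setting the 4α (3,4-trans) centre.

Step 13
Reactants: 17 hexadeca-O-benzyl-8,8',8'''-tribromo tetramer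
Product: 18 CNP0120618.2
Conditions: H2 (1 atm), Pd(OH)2/C, Et3N, THF–MeOH–H2O, rt
Reagents that add atoms: none
Why: catalytic hydrogenolysis that should cleave the sixteen benzyl ethers and the three aryl C–Br bonds in one operation under buffered conditions that leave the acid-labile interflavan bonds and all stereocentres untouched.

**Compound list**
1 | 3,4-bis(benzyloxy)benzaldehyde | O=Cc1ccc(OCc2ccccc2)c(OCc2ccccc2)c1 | starting material
2 | rac-1-[3,4-bis(benzyloxy)phenyl]-2,2,2-trichloroethan-1-ol | OC(c1ccc(OCc2ccccc2)c(OCc2ccccc2)c1)C(Cl)(Cl)Cl | intermediate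
3 | 3,5-bis(benzyloxy)phenol | Oc1cc(OCc2ccccc2)cc(OCc2ccccc2)c1 | starting material
4 | rac-2-[3,5-bis(benzyloxy)phenoxy]-2-[3,4-bis(benzyloxy)phenyl]acetic acid | OC(=O)C(Oc1cc(OCc2ccccc2)cc(OCc2ccccc2)c1)c1ccc(OCc2ccccc2)c(OCc2ccccc2)c1 | intermediate
5 | mixed isobutyl carbonic anhydride of acid 4 (not isolated) | CC(C)COC(=O)OC(=O)C(Oc1cc(OCc2ccccc2)cc(OCc2ccccc2)c1)c1ccc(OCc2ccccc2)c(OCc2ccccc2)c1 | intermediate
6 | rac-1-diazo-3-[3,5-bis(benzyloxy)phenoxy]-3-[3,4-bis(benzyloxy)phenyl]propan-2-one | [N-]=[N+]=CC(=O)C(Oc1cc(OCc2ccccc2)cc(OCc2ccccc2)c1)c1ccc(OCc2ccccc2)c(OCc2ccccc2)c1 | intermediate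
7 | norcaradiene: furan-3-one fused to a cyclopropane whose carbon C4 is bonded to C8a and C4a of the dearomatised ring A (diastereomer mixture, not isolated) | O=C1C(c2ccc(OCc3ccccc3)c(OCc3ccccc3)c2)OC23C=C(OCc4ccccc4)C=C(OCc4ccccc4)C2C13 | intermediate
8 | 5,7-bis(benzyloxy)-2-[3,4-bis(benzyloxy)phenyl]-2H-cyclohepta[b]furan-3(3aH)-one, cycloheptatriene valence tautomer of 7 (not isolated) | O=C1C(c2ccc(OCc3ccccc3)c(OCc3ccccc3)c2)OC2=CC(OCc3ccccc3)=CC(OCc3ccccc3)=CC12 | intermediate
9 | rac-5,7-bis(benzyloxy)-2-[3,4-bis(benzyloxy)phenyl]chroman-3-one (tetra-O-benzyl flavan-3-one) | O=C1Cc2c(OCc3ccccc3)cc(OCc3ccccc3)cc2OC1c1ccc(OCc2ccccc2)c(OCc2ccccc2)c1 | intermediate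
10 | (2S,3S)-5,7,3',4'-tetra-O-benzylepicatechin (ent-epicatechin ether, 2,3-cis) | C1[C@H](O)[C@H](c8ccc(OCc9ccccc9)c(OCc9ccccc9)c8)Oc2cc(OCc9ccccc9)cc(OCc9ccccc9)c21 | intermediate
11 | (2S,3S)-8-bromo-5,7,3',4'-tetra-O-benzylepicatechin | C1[C@H](O)[C@H](c8ccc(OCc9ccccc9)c(OCc9ccccc9)c8)Oc2c(Br)c(OCc9ccccc9)cc(OCc9ccccc9)c21 | intermediate
12 | (2R,3R)-5,7,3',4'-tetra-O-benzylepicatechin (2,3-cis) | C1[C@@H](O)[C@@H](c8ccc(OCc9ccccc9)c(OCc9ccccc9)c8)Oc2cc(OCc9ccccc9)cc(OCc9ccccc9)c21 | intermediate
13 | 4β-(2-ethoxyethoxy) derivative of 12 (2,3-cis, 3,4-trans) | c9ccccc9COc1cc(OCc9ccccc9)c2c(c1)O[C@H](c8ccc(OCc9ccccc9)c(OCc9ccccc9)c8)[C@H](O)[C@H]2OCCOCC | intermediate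
14 | [tetra-O-benzylepicatechin]-(4β→6)-[8-bromo-tetra-O-benzyl-ent-epicatechin]; upper unit 2,3-cis-3,4-trans, lower unit (2S,3S) | c9ccccc9COc1cc(OCc9ccccc9)c2c(c1)O[C@H](c8ccc(OCc9ccccc9)c(OCc9ccccc9)c8)[C@H](O)[C@H]2c1c(OCc9ccccc9)c(Br)c2c(c1OCc9ccccc9)C[C@H](O)[C@H](c8ccc(OCc9ccccc9)c(OCc9ccccc9)c8)O2 | intermediate
15 | dimer 14 with a second bromine at C8 of the upper unit | c9ccccc9COc1cc(OCc9ccccc9)c2c(c1Br)O[C@H](c8ccc(OCc9ccccc9)c(OCc9ccccc9)c8)[C@H](O)[C@H]2c1c(OCc9ccccc9)c(Br)c2c(c1OCc9ccccc9)C[C@H](O)[C@H](c8ccc(OCc9ccccc9)c(OCc9ccccc9)c8)O2 | intermediate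
16 | dimer 15 with a 4α-(2-ethoxyethoxy) group, trans to 3-OH, at C4 of the lower ent-epicatechin unit | c9ccccc9COc1cc(OCc9ccccc9)c2c(c1Br)O[C@H](c8ccc(OCc9ccccc9)c(OCc9ccccc9)c8)[C@H](O)[C@H]2c1c(OCc9ccccc9)c(Br)c2c(c1OCc9ccccc9)[C@@H](OCCOCC)[C@H](O)[C@H](c8ccc(OCc9ccccc9)c(OCc9ccccc9)c8)O2 | intermediate
17 | hexadeca-O-benzyl tetramer with bromine at C8 of units 1, 2 and 4; linkages 4β→6, 4α→8, 4β→6 | c9ccccc9COc1cc(OCc9ccccc9)c2c(c1Br)O[C@H](c8ccc(OCc9ccccc9)c(OCc9ccccc9)c8)[C@H](O)[C@H]2c1c(OCc9ccccc9)c(Br)c2c(c1OCc9ccccc9)[C@@H](c1c(OCc9ccccc9)cc(OCc9ccccc9)c3c1O[C@H](c8ccc(OCc9ccccc9)c(OCc9ccccc9)c8)[C@H](O)[C@H]3c1c(OCc9ccccc9)c(Br)c3c(c1OCc9ccccc9)C[C@H](O)[C@H](c8ccc(OCc9ccccc9)c(OCc9ccccc9)c8)O3)[C@H](O)[C@H](c8ccc(OCc9ccccc9)c(OCc9ccccc9)c8)O2 | intermediate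
18 | CNP0120618.2 | Oc1cc(O)c2c(c1)O[C@H](c1ccc(O)c(O)c1)[C@H](O)[C@H]2c1c(O)cc2c(c1O)[C@@H](c1c(O)cc(O)c3c1O[C@H](c1ccc(O)c(O)c1)[C@H](O)[C@H]3c1c(O)cc3c(c1O)C[C@H](O)[C@H](c1ccc(O)c(O)c1)O3)[C@H](O)[C@H](c1ccc(O)c(O)c1)O2 | target

**Step count and risks**
Total step count: 13. Longest linear sequence: 11 steps (steps 1–6 and 9–13); step 7 and step 8 form the short branch.

Steps most likely to fail:

Step 4. The carbene may attack an ortho position of ring B (five-membered closure to a 2-indanone), dimerise, or the acid-induced rearrangement may stall at the cycloheptatriene stage. The fallback sets out from acid 4 and comes back at 9, and it keeps a five-to-six ring expansion. Acid 4 would be cyclised by intramolecular Friedel–Crafts acylation (trifluoroacetic anhydride, CH2Cl2, 0 °C) onto the equivalent ortho positions of ring A, to give rac-4,6-bis(benzyloxy)-2-[3,4-bis(benzyloxy)phenyl]benzofuran-3(2H)-one F1. This five-membered ketone would then be enlarged by one carbon with diazomethane and BF3·OEt2 (Tiffeneau–Demjanov-type homologation with migration of the electron-rich aryl carbon), which should give 9.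

Step 5 (and its mirror image, step 7). Epimerisation of C2 may be too slow relative to reduction, or the catalyst may discriminate poorly between the enantiomers of 9, so that enantiomeric purity is lost; the enol may also autoxidise. The fallback sets out from 9 and comes back at 10 and 12. Reduction with LiBH(s-Bu)3 in THF at −78 °C should give the racemic 2,3-cis alcohol, which is the 1:1 mixture of 10 and 12, both of which the route needs. Lipase-catalysed acylation with vinyl acetate would then resolve the pair: one enantiomer stays as the alcohol 10, and the other is taken, for this proposal, to be acylated to (2R,3R)-3-O-acetyl-5,7,3',4'-tetra-O-benzylepicatechin F2, which K2CO3 in methanol would convert into 12. If the lipase prefers the other enantiomer, the roles of 10 and 12 are exchanged.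

Step 11. Site selectivity of hydride abstraction may be poor: oxidation could occur at the doubly benzylic C4–H of the upper unit, or the bromine-deactivated lower unit could fail to react. The fallback sets out from 11 and comes back at 18, and it installs a latent C4 leaving group before dimerisation.
- Monomer 11 would be oxidised with DDQ and 2-ethoxyethanol to 8-bromo-4α-(2-ethoxyethoxy)-5,7,3',4'-tetra-O-benzyl-ent-epicatechin F3.
- Exchange with 2,6-dimethylbenzenethiol and BF3·OEt2 would give the 4α-(2,6-dimethylphenylthio) ether F4, which is inert to hard Lewis acids.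
- F4 (in excess) would be coupled through its C6 with 13 under BF3·OEt2, which activates only the C4–O group, to give the thio-substituted dimer F5.
- F5 would be coupled with 14 (in excess) under thiophilic activation with AgOTf to give the tetramer F6, which is 17 without the bromine on unit 1.
- Hydrogenolysis of F6 under the conditions of step 13 would give 18.

Further compounds
F1 | step 4 | rac-4,6-bis(benzyloxy)-2-[3,4-bis(benzyloxy)phenyl]benzofuran-3(2H)-one | O=C1C(c2ccc(OCc3ccccc3)c(OCc3ccccc3)c2)Oc2cc(OCc3ccccc3)cc(OCc3ccccc3)c12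
F2 | step 5 | (2R,3R)-3-O-acetyl-5,7,3',4'-tetra-O-benzylepicatechin | C1[C@@H](OC(C)=O)[C@@H](c8ccc(OCc9ccccc9)c(OCc9ccccc9)c8)Oc2cc(OCc9ccccc9)cc(OCc9ccccc9)c21
F3 | step 11 | 8-bromo-4α-(2-ethoxyethoxy)-5,7,3',4'-tetra-O-benzyl-ent-epicatechin (3,4-trans) | c1c(OCc9ccccc9)c(Br)c2c(c1OCc9ccccc9)[C@@H](OCCOCC)[C@H](O)[C@H](c8ccc(OCc9ccccc9)c(OCc9ccccc9)c8)O2
F4 | step 11 | 8-bromo-4α-(2,6-dimethylphenylthio)-5,7,3',4'-tetra-O-benzyl-ent-epicatechin (3,4-trans) | c1c(OCc9ccccc9)c(Br)c2c(c1OCc9ccccc9)[C@@H](Sc7c(C)cccc7C)[C@H](O)[C@H](c8ccc(OCc9ccccc9)c(OCc9ccccc9)c8)O2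
F5 | step 11 | [tetra-O-benzylepicatechin]-(4β→6)-[8-bromo-4α-(2,6-dimethylphenylthio)-tetra-O-benzyl-ent-epicatechin] | c9ccccc9COc1cc(OCc9ccccc9)c2c(c1)O[C@H](c8ccc(OCc9ccccc9)c(OCc9ccccc9)c8)[C@H](O)[C@H]2c1c(OCc9ccccc9)c(Br)c2c(c1OCc9ccccc9)[C@@H](Sc7c(C)cccc7C)[C@H](O)[C@H](c8ccc(OCc9ccccc9)c(OCc9ccccc9)c8)O2
F6 | step 11 | hexadeca-O-benzyl tetramer with bromine at C8 of units 2 and 4 only | c9ccccc9COc1cc(OCc9ccccc9)c2c(c1)O[C@H](c8ccc(OCc9ccccc9)c(OCc9ccccc9)c8)[C@H](O)[C@H]2c1c(OCc9ccccc9)c(Br)c2c(c1OCc9ccccc9)[C@@H](c1c(OCc9ccccc9)cc(OCc9ccccc9)c3c1O[C@H](c8ccc(OCc9ccccc9)c(OCc9ccccc9)c8)[C@H](O)[C@H]3c1c(OCc9ccccc9)c(Br)c3c(c1OCc9ccccc9)C[C@H](O)[C@H](c8ccc(OCc9ccccc9)c(OCc9ccccc9)c8)O3)[C@H](O)[C@H](c8ccc(OCc9ccccc9)c(OCc9ccccc9)c8)O2
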